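**Retrosynthetic overview**
1. Target 18 ⇐ acyclic silylated ynone 15 (C3 carbonyl, C4≡C4a). Ring A (carbocycle) closes first by amine-catalysed C5→C4a carbocyclisation; ring B (pyran) closes second by desilylative cyclodehydration of the C1 hydroxyl onto C3.
2. Ynone 15 ⇐ core alkyne 7 + CO + side-chain (E)-vinyl iodide 14 (carbonylative Sonogashira).
3. Core 7 ⇐ chelation-controlled acetyl-anion addition (sets C7) ⇐ alkyne 4 ⇐ (S)-proline cross-aldol of aldehyde 1 with methylglyoxal 2 (sets C8 and C8a).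
4. Side chain 14 ⇐ Felkin–Anh vinylation (sets C3′) of ketone 12 ⇐ (R)-proline cross-aldol of propanal 8 with 2 (sets C4′ and C5′).

Assumption: the target is taken exactly as drawn, i.e. (7S,8R,8aS)-3-[(1E,3R,4S,5S)-3,4-dihydroxy-3,5-dimethylhept-1-en-1-yl]-7,8-dihydroxy-7-methyl-1,7,8,8a-tetrahydro-6H-isochromen-6-one; isochromenone numbering (C1 to C8a) and primed side-chain numbering (C1′ to C7′) are used for atoms throughout.

**Step 1**
Reactants: 1 3-[(tert-butyldimethylsilyl)oxy]propanal; 2 2-oxopropanal (methylglyoxal, 40 wt% in water)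
Product: 3 (2S,3R)-2-{[(tert-butyldimethylsilyl)oxy]methyl}-3-hydroxy-4-oxopentanal
Conditions: (S)-proline (20 mol%), DMF, 4 °C, 2 (3 equiv), slow addition of 1 over 24 h
Reagents that add atoms: none
Why: Enamine cross-aldol (proline catalysis, Houk–List transition state): slow addition of donor 1 to the more electrophilic formyl group of 2 suppresses self-aldol, and (S)-proline delivers the anti adduct, setting C8a (S) and C8 (R) as the first stereocenters.

**Step 2**
Reactants: 3 (2S,3R)-2-{[(tert-butyldimethylsilyl)oxy]methyl}-3-hydroxy-4-oxopentanal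
Product: 4 (3R,4S)-4-{[(tert-butyldimethylsilyl)oxy]methyl}-3-hydroxyhex-5-yn-2-one
Conditions: dimethyl (1-diazo-2-oxopropyl)phosphonate, K2CO3, MeOH, 0 °C, 3 h
Reagents that add atoms: dimethyl (1-diazo-2-oxopropyl)phosphonate COP(=O)(OC)C(=[N+]=[N-])C(C)=O
Why: Ohira–Bestmann (Seyferth–Gilbert) homologation turns only the aldehyde into the terminal alkyne (new carbon = C4) under carbonate/methanol at 0 °C, conditions mild enough to keep the ketol, the silyl ether and both stereocenters intact.

**Step 3**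
Reactants: 4 (3R,4S)-4-{[(tert-butyldimethylsilyl)oxy]methyl}-3-hydroxyhex-5-yn-2-one
Product: 6 (3S,4R,5S)-5-{[(tert-butyldimethylsilyl)oxy]methyl}-3,4-dihydroxy-3-methylhept-6-yn-2-one, via enol ether 5 (not isolated)
Conditions: ethyl vinyl ether, t-BuLi (3.5 equiv), THF, −78 → 0 °C; MgBr2·OEt2, −78 °C; inverse addition of 4, −78 °C; then 0.5 M HCl, THF, 0 °C
Reagents that add atoms: ethyl vinyl ether C=COCC; water O
Why: Chelation-controlled (Cram cyclic model) 1,2-addition of an acetyl anion equivalent: the magnesium alkoxide of the C8 hydroxyl and the C7 carbonyl form a five-membered chelate that is attacked from the side of the C8 hydrogen, giving the syn (threo) diol with C7 (S), and dilute acid then hydrolyses the enol ether 5 to the methyl ketone.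

**Step 4**
Reactants: 6 (3S,4R,5S)-5-{[(tert-butyldimethylsilyl)oxy]methyl}-3,4-dihydroxy-3-methylhept-6-yn-2-one
Product: 7 (3S,4R,5S)-5-{[(tert-butyldimethylsilyl)oxy]methyl}-3-methyl-3,4-bis[(triethylsilyl)oxy]hept-6-yn-2-one
Conditions: TESOTf (2.6 equiv), 2,6-lutidine, CH2Cl2, −78 → 0 °C
Reagents that add atoms: triethylsilyl trifluoromethanesulfonate CC[Si](CC)(CC)OS(=O)(=O)C(F)(F)F
Why: Silyl triflate silylation caps the secondary and the tertiary hydroxyl so that neither can add to the ynone formed later (the 5-exo oxa-Michael addition of the C7 hydroxyl would otherwise outrun carbocyclisation); no stereocenter is touched.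

**Step 5**
Reactants: 8 propanal; 2 2-oxopropanal (methylglyoxal, 40 wt% in water)
Product: 9 (2R,3S)-3-hydroxy-2-methyl-4-oxopentanal
Conditions: (R)-proline (10 mol%), DMF, 4 °C, 2 (3 equiv), slow addition of 8 over 24 h
Reagents that add atoms: none
Why: The same proline enamine cross-aldol as in step 1, run with (R)-proline, gives the anti adduct of opposite absolute sense and so sets C5′ and C4′ with the configuration of the target.

**Step 6**
Reactants: 9 (2R,3S)-3-hydroxy-2-methyl-4-oxopentanal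
Product: 10 (2R,3S)-2-methyl-4-oxo-3-[(triethylsilyl)oxy]pentanal
Conditions: TESOTf, 2,6-lutidine, CH2Cl2, −78 °C
Reagents that add atoms: triethylsilyl trifluoromethanesulfonate CC[Si](CC)(CC)OS(=O)(=O)C(F)(F)F
Why: Silylation blocks retro-aldol and β-elimination of the hydroxy aldehyde and installs the poorly chelating α-silyloxy group that steers the later addition to the ketone.

**Step 7**
Reactants: 10 (2R,3S)-2-methyl-4-oxo-3-[(triethylsilyl)oxy]pentanal
Product: 11 (3S,4S)-4-methyl-3-[(triethylsilyl)oxy]hex-5-en-2-one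
Conditions: Ph3PCH3Br (1.05 equiv), KN(SiMe3)2, THF, −78 → 0 °C
Reagents that add atoms: methyltriphenylphosphonium bromide C[P+](c1ccccc1)(c1ccccc1)c1ccccc1.[Br-]
Why: Wittig methylenation: at −78 °C one equivalent of the ylide reacts with the aldehyde much faster than with the hindered α-silyloxy methyl ketone, and the cold, short exposure does not epimerise C5′.

**Step 8**
Reactants: 11 (3S,4S)-4-methyl-3-[(triethylsilyl)oxy]hex-5-en-2-one
Product: 12 (3S,4S)-4-methyl-3-[(triethylsilyl)oxy]hexan-2-one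
Conditions: H2 (1 atm), Pd/C, EtOAc, 23 °C
Reagents that add atoms: none
Why: Heterogeneous hydrogenation saturates the terminal alkene to the ethyl group (completing the sec-butyl terminus) and leaves the ketone and the silyl ether untouched.

**Step 9**
Reactants: 12 (3S,4S)-4-methyl-3-[(triethylsilyl)oxy]hexan-2-one
Product: 14 (1E,3R,4S,5S)-1-iodo-3,5-dimethyl-4-[(triethylsilyl)oxy]hept-1-en-3-ol, via vinylstannane 13 (not isolated)
Conditions: (E)-Bu3SnCH=CHSnBu3, n-BuLi, THF, −78 °C; 12, −78 °C; H2O; then I2, CH2Cl2, 0 °C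
Reagents that add atoms: (E)-1,2-bis(tributylstannyl)ethene CCCC[Sn](CCCC)(CCCC)/C=C/[Sn](CCCC)(CCCC)CCCC; iodine II
Why: Felkin–Anh (non-chelation) 1,2-addition of the vinyllithium to the α-silyloxy ketone, with the carbon–OSi bond anti to the incoming nucleophile, sets C3′ (R) anti to the C4′ oxygen, and iododestannylation with retention then gives the (E)-vinyl iodide.

**Step 10**
Reactants: 7 (3S,4R,5S)-5-{[(tert-butyldimethylsilyl)oxy]methyl}-3-methyl-3,4-bis[(triethylsilyl)oxy]hept-6-yn-2-one; 14 (1E,3R,4S,5S)-1-iodo-3,5-dimethyl-4-[(triethylsilyl)oxy]hept-1-en-3-ol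
Product: 15 (3S,4R,5S,9E,11R,12S,13S)-5-{[(tert-butyldimethylsilyl)oxy]methyl}-11-hydroxy-3,11,13-trimethyl-3,4,12-tris[(triethylsilyl)oxy]pentadec-9-en-6-yne-2,8-dione
Conditions: PdCl2(PPh3)2 (5 mol%), CuI (5 mol%), CO (1 atm), Et3N, THF, 23 °C
Reagents that add atoms: carbon monoxide [C-]#[O+]
Why: Carbonylative Sonogashira coupling: oxidative addition of zerovalent palladium into the vinyl carbon–iodine bond, CO insertion and transfer of the copper acetylide of 7 join the two halves as the alkynyl vinyl ketone (new carbonyl = C3) with retention of the E alkene and without touching any stereocenter.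

**Step 11**
Reactants: 15 (3S,4R,5S,9E,11R,12S,13S)-5-{[(tert-butyldimethylsilyl)oxy]methyl}-11-hydroxy-3,11,13-trimethyl-3,4,12-tris[(triethylsilyl)oxy]pentadec-9-en-6-yne-2,8-dione
Product: 18 (7S,8R,8aS)-3-[(1E,3R,4S,5S)-3,4-dihydroxy-3,5-dimethylhept-1-en-1-yl]-7,8-dihydroxy-7-methyl-1,7,8,8a-tetrahydro-6H-isochromen-6-one, via silylated enedione 16 (not isolated), via desilylated enedione 17 (not isolated)
Conditions: DABCO (30 mol%), CHCl3, 23 °C; then HF·pyridine, pyridine, THF, 0 → 23 °C
Reagents that add atoms: none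
Why: Proposed new method: DABCO adds reversibly to the ynone β-carbon C4a to give a β-ammonium allenolate that is basic enough to deprotonate the C5 methyl of the tethered ketone, the resulting enolate closes ring A by 6-exo attack on C4a with loss of DABCO (an addition–elimination that gives the E/Z-equilibrating enedione 16), and HF·pyridine then strips all four silyl groups so that the freed C1 hydroxyl of the Z isomer adds to the C3 carbonyl and water is lost towards C5, closing ring B as the push–pull dienol ether; C8a from step 1 is kept or, should it enolise, is expected to be re-protonated anti to the pseudo-axial C8 oxygen to the same configuration; the closest known reaction types are tertiary-amine- and phosphine-catalysed cycloisomerisations of ynones that carry a tethered carbon pronucleophile, which have not been shown for an unactivated methyl ketone feeding a dehydrative pyran closure.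

**Compound list**
1 | 3-[(tert-butyldimethylsilyl)oxy]propanal | O=CCCO[Si](C)(C)C(C)(C)C | starting material
2 | 2-oxopropanal (methylglyoxal, 40 wt% in water) | CC(=O)C=O | starting material
3 | (2S,3R)-2-{[(tert-butyldimethylsilyl)oxy]methyl}-3-hydroxy-4-oxopentanal | O=C[C@@H](CO[Si](C)(C)C(C)(C)C)[C@@H](O)C(C)=O | intermediate
4 | (3R,4S)-4-{[(tert-butyldimethylsilyl)oxy]methyl}-3-hydroxyhex-5-yn-2-one | C#C[C@@H](CO[Si](C)(C)C(C)(C)C)[C@@H](O)C(C)=O | intermediate
5 | (3S,4R,5S)-5-{[(tert-butyldimethylsilyl)oxy]methyl}-2-ethoxy-3-methylhept-1-en-6-yne-3,4-diol | C#C[C@@H](CO[Si](C)(C)C(C)(C)C)[C@@H](O)[C@](C)(O)C(=C)OCC | intermediate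
6 | (3S,4R,5S)-5-{[(tert-butyldimethylsilyl)oxy]methyl}-3,4-dihydroxy-3-methylhept-6-yn-2-one | C#C[C@@H](CO[Si](C)(C)C(C)(C)C)[C@@H](O)[C@](C)(O)C(C)=O | intermediate
7 | (3S,4R,5S)-5-{[(tert-butyldimethylsilyl)oxy]methyl}-3-methyl-3,4-bis[(triethylsilyl)oxy]hept-6-yn-2-one | C#C[C@@H](CO[Si](C)(C)C(C)(C)C)[C@@H](O[Si](CC)(CC)CC)[C@](C)(O[Si](CC)(CC)CC)C(C)=O | intermediate
8 | propanal | CCC=O | starting material
9 | (2R,3S)-3-hydroxy-2-methyl-4-oxopentanal | O=C[C@H](C)[C@H](O)C(C)=O | intermediate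
10 | (2R,3S)-2-methyl-4-oxo-3-[(triethylsilyl)oxy]pentanal | O=C[C@H](C)[C@H](O[Si](CC)(CC)CC)C(C)=O | intermediate
11 | (3S,4S)-4-methyl-3-[(triethylsilyl)oxy]hex-5-en-2-one | C=C[C@H](C)[C@H](O[Si](CC)(CC)CC)C(C)=O | intermediate
12 | (3S,4S)-4-methyl-3-[(triethylsilyl)oxy]hexan-2-one | CC[C@H](C)[C@H](O[Si](CC)(CC)CC)C(C)=O | intermediate
13 | (1E,3R,4S,5S)-3,5-dimethyl-1-(tributylstannyl)-4-[(triethylsilyl)oxy]hept-1-en-3-ol | CC[C@H](C)[C@H](O[Si](CC)(CC)CC)[C@](C)(O)/C=C/[Sn](CCCC)(CCCC)CCCC | intermediate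
14 | (1E,3R,4S,5S)-1-iodo-3,5-dimethyl-4-[(triethylsilyl)oxy]hept-1-en-3-ol | CC[C@H](C)[C@H](O[Si](CC)(CC)CC)[C@](C)(O)/C=C/I | intermediate
15 | (3S,4R,5S,9E,11R,12S,13S)-5-{[(tert-butyldimethylsilyl)oxy]methyl}-11-hydroxy-3,11,13-trimethyl-3,4,12-tris[(triethylsilyl)oxy]pentadec-9-en-6-yne-2,8-dione | CC[C@H](C)[C@H](O[Si](CC)(CC)CC)[C@](C)(O)/C=C/C(=O)C#C[C@@H](CO[Si](C)(C)C(C)(C)C)[C@@H](O[Si](CC)(CC)CC)[C@](C)(O[Si](CC)(CC)CC)C(C)=O | intermediate
16 | (2S,3R,4S,5Z)-4-{[(tert-butyldimethylsilyl)oxy]methyl}-5-{(3E,5R,6S,7S)-5-hydroxy-5,7-dimethyl-2-oxo-6-[(triethylsilyl)oxy]non-3-en-1-ylidene}-2-methyl-2,3-bis[(triethylsilyl)oxy]cyclohexan-1-one | CC[C@H](C)[C@H](O[Si](CC)(CC)CC)[C@](C)(O)/C=C/C(=O)/C=C1/CC(=O)[C@@](C)(O[Si](CC)(CC)CC)[C@H](O[Si](CC)(CC)CC)[C@@H]1CO[Si](C)(C)C(C)(C)C | intermediate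
17 | (2S,3R,4S,5Z)-5-[(3E,5R,6S,7S)-5,6-dihydroxy-5,7-dimethyl-2-oxonon-3-en-1-ylidene]-2,3-dihydroxy-4-(hydroxymethyl)-2-methylcyclohexan-1-one | CC[C@H](C)[C@H](O)[C@](C)(O)/C=C/C(=O)/C=C1/CC(=O)[C@@](C)(O)[C@H](O)[C@@H]1CO | intermediate
18 | (7S,8R,8aS)-3-[(1E,3R,4S,5S)-3,4-dihydroxy-3,5-dimethylhept-1-en-1-yl]-7,8-dihydroxy-7-methyl-1,7,8,8a-tetrahydro-6H-isochromen-6-one | CC[C@H](C)[C@H](O)[C@](C)(O)/C=C/C1=CC2=CC(=O)[C@@](C)(O)[C@H](O)[C@@H]2CO1 | target

**Step count and risks**
Total step count: 11. Longest linear sequence: 7 (steps 5 to 11; the core branch is steps 1 to 4, then 10 and 11).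

The three steps most likely to fail:

Step 11 (proposed new cascade). The methyl ketone may be too weak a carbon acid for the amine-generated allenolate, γ-deprotonation at C8a may divert material to an allenone, and the E isomer of 16 may cyclise slowly. The fallback uses known reactions, sets out from 15 and comes back at 18, and builds ring B before ring A. Conjugate addition of diethylamine to the ynone gives the diethylamino enone F1. Aqueous HF in MeCN then removes the silyl groups, the freed primary C1 hydroxyl closes onto C3, and the iminium is hydrolysed, giving the 2,3-dihydro-4H-pyran-4-one F2. An intramolecular aldol condensation of the methyl ketone onto the pyranone carbonyl (catalytic KOt-Bu in t-BuOH, or DBU in MeCN) closes ring A and gives 18.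

Step 1 (step 5 is the same reaction with the easier donor propanal). Aqueous methylglyoxal is largely hydrated and oligomeric, may react slowly or self-condense, and its keto group could perturb the usual facial model. The fallback sets out from 1 and comes back at 3. The acceptor is replaced by the non-enolisable α-thioacetal aldehyde 2-methyl-1,3-dithiane-2-carbaldehyde F3 (from 2-methyl-1,3-dithiane, n-BuLi, then DMF). The same (S)-proline cross-aldol gives the dithiane adduct F4, and MeI with CaCO3 in aqueous MeCN unmasks the ketone to return 3.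

Step 2. The unprotected β-hydroxy aldehyde and secondary ketol of 3 can undergo retro-aldol cleavage, dehydration or ketol isomerisation under carbonate/methanol. The fallback sets out from 3 and comes back at 4. TESCl and imidazole give the silyl ether F5, whose aldehyde is homologated with the Ohira–Bestmann reagent (no free alkoxide, so no retro-aldol) to the silyl alkyne F6. PPTS in MeOH at 0 °C then removes the secondary triethylsilyl ether in the presence of the primary TBS ether and returns 4.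

**Further compounds**
F1 | step 11 | (3S,4R,5S,9E,11R,12S,13S)-5-{[(tert-butyldimethylsilyl)oxy]methyl}-6-(diethylamino)-11-hydroxy-3,11,13-trimethyl-3,4,12-tris[(triethylsilyl)oxy]pentadeca-6,9-diene-2,8-dione (geometry of the 6,7-alkene not fixed) | CC[C@H](C)[C@H](O[Si](CC)(CC)CC)[C@](C)(O)/C=C/C(=O)C=C(N(CC)CC)[C@@H](CO[Si](C)(C)C(C)(C)C)[C@@H](O[Si](CC)(CC)CC)[C@](C)(O[Si](CC)(CC)CC)C(C)=O
F2 | step 11 | (3S)-6-[(1E,3R,4S,5S)-3,4-dihydroxy-3,5-dimethylhept-1-en-1-yl]-3-[(1R,2S)-1,2-dihydroxy-2-methyl-3-oxobutyl]-2,3-dihydro-4H-pyran-4-one | CC[C@H](C)[C@H](O)[C@](C)(O)/C=C/C1=CC(=O)[C@@H](CO1)[C@@H](O)[C@](C)(O)C(C)=O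
F3 | step 1 | 2-methyl-1,3-dithiane-2-carbaldehyde | CC1(C=O)SCCCS1
F4 | step 1 | (2S,3R)-2-{[(tert-butyldimethylsilyl)oxy]methyl}-3-hydroxy-3-(2-methyl-1,3-dithian-2-yl)propanal | O=C[C@@H](CO[Si](C)(C)C(C)(C)C)[C@@H](O)C1(C)SCCCS1
F5 | step 2 | (2S,3R)-2-{[(tert-butyldimethylsilyl)oxy]methyl}-4-oxo-3-[(triethylsilyl)oxy]pentanal | O=C[C@@H](CO[Si](C)(C)C(C)(C)C)[C@@H](O[Si](CC)(CC)CC)C(C)=O
F6 | step 2 | (3R,4S)-4-{[(tert-butyldimethylsilyl)oxy]methyl}-3-[(triethylsilyl)oxy]hex-5-yn-2-one | C#C[C@@H](CO[Si](C)(C)C(C)(C)C)[C@@H](O[Si](CC)(CC)CC)C(C)=O
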